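**Retrosynthetic overview**
1. Target 18 ⇐ methyl ester 17 ⇐ diketone 15 by double methylenation; the C10 side chain is the dimer of methyl vinyl ketone plus two CH2.
2. 15 ⇐ C8-prenyl chromanone 11 + 3-methyleneheptane-2,6-dione 13 by a catalytic asymmetric dearomative Michael addition/protonation that sets the quaternary carbon and the side-chain CH in one step.
3. 11 ⇐ tricyclic lactone 8 (lactone methanolysis, nuclear prenylation); 8 ⇐ 8-tigloyl dihydrocoumarin 7 by quinine-catalysed oxa-Michael ring closure (cis-2,3-dimethylpyranone).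
4. 7 ⇐ (S)-dihydrocoumarin 5 (C8 acylation) ⇐ phloroglucinol + (E)-hex-2-enal by iminium-catalysed Friedel–Crafts/hemiacetalisation and lactol oxidation (first stereocentre).
5. Ring order: lactone ring (temporary; blocks one oxygen so the pyranone can only close on the other) → pyranone ring → lactone reopened → dearomatised carbocycle.

Assumption: the sense of induction in steps 1 and 4 is taken from the models given there (the enantiomeric or pseudo-enantiomeric catalyst is used if a sense is found reversed), and the target is handled as the drawn 5-hydroxy-4,7-dioxo tautomer.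

**Step 1**
Reactants: 1 phloroglucinol; 2 (E)-hex-2-enal
Product: 4 (4S)-4-propylchromane-2,5,7-triol (lactol; C2 epimers), via open-chain aldehyde 3 (not isolated)
Conditions: (R)-α,α-bis[3,5-bis(trifluoromethyl)phenyl]prolinol trimethylsilyl ether (10 mol %), PhCO2H (10 mol %), THF, 0 °C, slow addition of 2 over 4 h
Reagents that add atoms: none
Why: Iminium-catalysed Friedel–Crafts conjugate addition then hemiacetalisation; the (R)-catalyst shields one face of the (E)-iminium so the arene adds to the β-carbon to give 4S, symmetric 1 gives a single regioisomer, and slow addition of 2 keeps 1 in excess in solution and suppresses bis-alkylation.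

**Step 2**
Reactants: 4 (4S)-4-propylchromane-2,5,7-triol
Product: 5 (4S)-5,7-dihydroxy-4-propyl-3,4-dihydro-2H-chromen-2-one
Conditions: Ag2CO3 on Celite, toluene/dioxane, 80 °C
Reagents that add atoms: none
Why: Fétizon oxidation converts the lactol into the δ-lactone without phenol protection and does not touch C4.

**Step 3**
Reactants: 5 (4S)-5,7-dihydroxy-4-propyl-3,4-dihydro-2H-chromen-2-one; 6 tigloyl chloride
Product: 7 (4S)-5,7-dihydroxy-8-[(2E)-2-methylbut-2-enoyl]-4-propyl-3,4-dihydro-2H-chromen-2-one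
Conditions: AlCl3 (3.5 equiv), PhNO2/ClCH2CH2Cl, 0 °C to rt
Reagents that add atoms: none
Why: Friedel–Crafts C-acylation goes to C8 (ortho to 7-OH, para to 5-OH) rather than C6 between the two hydroxyls, as in the acylation of 5,7-dihydroxy-4-alkylcoumarins; the minor 6-acyl isomer is removed by chromatography, and the lactone oxygen leaves 7-OH as the only hydroxyl ortho to the enone.

**Step 4**
Reactants: 7 (4S)-5,7-dihydroxy-8-[(2E)-2-methylbut-2-enoyl]-4-propyl-3,4-dihydro-2H-chromen-2-one
Product: 8 (4S,8R,9S)-5-hydroxy-8,9-dimethyl-4-propyl-3,4,8,9-tetrahydro-2H,10H-pyrano[2,3-f]chromene-2,10-dione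
Conditions: (−)-quinine (20 mol %), PhCl, rt
Reagents that add atoms: none
Why: Quinine-catalysed intramolecular oxa-Michael addition, known for 7-hydroxy-8-tigloylcoumarins, gives the kinetic cis-2,3-dimethylchromanone; the quinuclidinium-bound phenolate adds to one enone face (O–CH centre R) and the enol is protonated to the cis isomer (CH–C=O centre S).

**Step 5**
Reactants: 8 the tricyclic lactone-chromanone; 9 prenyl bromide
Product: 11 methyl (3S)-3-[(2R,3S)-5,7-dihydroxy-2,3-dimethyl-8-(3-methylbut-2-en-1-yl)-4-oxo-3,4-dihydro-2H-chromen-6-yl]hexanoate, via ring-opened methyl ester 10 (not isolated)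
Conditions: NaOMe (3 equiv), MeOH, 0 °C, 30 min; then 9 (1.2 equiv), 0 °C, 3 h; AcOH quench
Reagents that add atoms: sodium methoxide in methanol (supplies the ester OCH3), C[O-].[Na+]
Why: Methoxide opens the aryl lactone to phenolate 10 and the acylphloroglucinol-type dianion is C-prenylated at its only free ring carbon (classical nuclear prenylation in protic medium); the dianionic ring lowers the acidity at C3, so the cis-chromanone is kept at 0 °C.

**Step 6**
Reactants: 12 methyl vinyl ketone (2 equiv)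
Product: 13 3-methyleneheptane-2,6-dione
Conditions: DABCO (15 mol %), THF, rt
Reagents that add atoms: none
Why: Amine-catalysed Rauhut–Currier (Baylis–Hillman type) head-to-tail dimerisation of the vinyl ketone.

**Step 7**
Reactants: 11 the C8-prenyl dihydroxychromanone ester; 13 3-methyleneheptane-2,6-dione
Product: 15 methyl (3S)-3-[(2R,3S,8R)-8-[(2R)-2-acetyl-5-oxohexyl]-5-hydroxy-2,3-dimethyl-8-(3-methylbut-2-en-1-yl)-4,7-dioxo-3,4,7,8-tetrahydro-2H-chromen-6-yl]hexanoate, via side-chain enol 14 (not isolated)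
Conditions: 9-amino-9-deoxy-epi-quinidine or 9-amino-9-deoxy-epi-quinine 3,5-bis(trifluoromethyl)phenyl squaramide (20 mol %; pseudo-enantiomer as required to give 15), 13 (1.5 equiv), toluene, 4 Å MS, −20 °C
Reagents that add atoms: none
Why: Proposed new method: dearomative conjugate addition–enantioselective protonation; the catalyst quinuclidine deprotonates the acidic 7-OH to a tight chiral ammonium phenolate, the squaramide NH pair binds the s-cis enone carbonyl of 13, C8 (prenyl-bearing, ortho to O−; C6 is blocked by the branched chain) adds to the terminal CH2 on the face left open by the catalyst to set the quaternary centre (8R), and the still-bound side-chain enol(ate) 14 is protonated on one face by the adjacent quinuclidinium N–H to set the acetyl-bearing carbon (R), with formation of the chelated vinylogous acid driving the dearomatisation; the closest known reactions are cinchona-catalysed tandem conjugate addition–protonation that sets 1,3-related stereocentres from trisubstituted carbon nucleophiles and α-substituted acceptors, and base- or phase-transfer-mediated alkylative dearomatisation of prenylated acylphloroglucinols with enals; new here are the dearomatising phenolic nucleophile and the α-alkyl vinyl ketone acceptor.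

**Step 8**
Reactants: 15 the diketone ester
Product: 17 methyl (3S)-3-[(2R,3S,8R)-5-hydroxy-2,3-dimethyl-8-(3-methylbut-2-en-1-yl)-8-[(2R)-5-methyl-2-(prop-1-en-2-yl)hex-5-en-1-yl]-4,7-dioxo-3,4,7,8-tetrahydro-2H-chromen-6-yl]hexanoate, via mono-methylenated ketone 16 (not isolated)
Conditions: Ph3PCH3Br (6 equiv), KN(SiMe3)2 (5.5 equiv), THF, 0 °C; then 15, −78 to 0 °C
Reagents that add atoms: methyltriphenylphosphonium bromide (as its ylide; supplies both CH2 groups), C[P+](c1ccccc1)(c1ccccc1)c1ccccc1.[Br-]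
Why: Double Wittig methylenation of the two methyl ketones; base is kept below the phosphonium salt so no free amide is present, the ring system sits as its unreactive enolate, the ester is inert, and any enolisation is at the methyl side so the α-stereocentre is kept.

**Step 9**
Reactants: 17 the methyl ester
Product: 18 (3S)-3-[(2R,3S,8R)-5-hydroxy-2,3-dimethyl-8-(3-methylbut-2-en-1-yl)-8-[(2R)-5-methyl-2-(prop-1-en-2-yl)hex-5-en-1-yl]-4,7-dioxo-3,4,7,8-tetrahydro-2H-chromen-6-yl]hexanoic acid (target)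
Conditions: LiOH (3 equiv), THF/H2O, 0 °C to rt; then 1 M HCl to pH 4 at 0 °C
Reagents that add atoms: lithium hydroxide (supplies the acid OH oxygen), [Li+].[OH-]
Why: Saponification of the methyl ester; the vinylogous acid is present as its enolate, which protects the chromanone from C3 epimerisation, and mild acidification avoids acid-induced prenyl cyclisation.

**Compound list**
1 | phloroglucinol (benzene-1,3,5-triol) | Oc1cc(O)cc(O)c1 | starting material
2 | (E)-hex-2-enal | CCC/C=C/C=O | starting material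
3 | (3S)-3-(2,4,6-trihydroxyphenyl)hexanal | O=CC[C@H](CCC)c1c(O)cc(O)cc1O | intermediate
4 | (4S)-4-propylchromane-2,5,7-triol (lactol, C2 epimers) | OC1C[C@H](CCC)c2c(O)cc(O)cc2O1 | intermediate
5 | (4S)-5,7-dihydroxy-4-propyl-3,4-dihydro-2H-chromen-2-one | O=C1C[C@H](CCC)c2c(O)cc(O)cc2O1 | intermediate
6 | tigloyl chloride, (2E)-2-methylbut-2-enoyl chloride | C/C=C(\C)C(=O)Cl | starting material
7 | (4S)-5,7-dihydroxy-8-[(2E)-2-methylbut-2-enoyl]-4-propyl-3,4-dihydro-2H-chromen-2-one | O=C1C[C@H](CCC)c2c(O)cc(O)c(C(=O)/C(C)=C/C)c2O1 | intermediate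
8 | (4S,8R,9S)-5-hydroxy-8,9-dimethyl-4-propyl-3,4,8,9-tetrahydro-2H,10H-pyrano[2,3-f]chromene-2,10-dione (dihydrocoumarin with a cis-dimethylpyranone fused at C7–O/C8) | O=C1C[C@H](CCC)c2c(O)cc3O[C@H](C)[C@H](C)C(=O)c3c2O1 | intermediate
9 | prenyl bromide, 1-bromo-3-methylbut-2-ene | CC(C)=CCBr | starting material
10 | methyl (3S)-3-[(2R,3S)-5,7-dihydroxy-2,3-dimethyl-4-oxo-3,4-dihydro-2H-chromen-6-yl]hexanoate | CCC[C@@H](CC(=O)OC)c1c(O)cc2O[C@H](C)[C@H](C)C(=O)c2c1O | intermediate
11 | methyl (3S)-3-[(2R,3S)-5,7-dihydroxy-2,3-dimethyl-8-(3-methylbut-2-en-1-yl)-4-oxo-3,4-dihydro-2H-chromen-6-yl]hexanoate | CCC[C@@H](CC(=O)OC)c1c(O)c(CC=C(C)C)c2O[C@H](C)[C@H](C)C(=O)c2c1O | intermediate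
12 | methyl vinyl ketone (but-3-en-2-one) | C=CC(C)=O | starting material
13 | 3-methyleneheptane-2,6-dione | CC(=O)CCC(=C)C(C)=O | intermediate
14 | side-chain enol of 15: methyl (3S)-3-[(2R,3S,8R)-5-hydroxy-8-[2-(1-hydroxyethylidene)-5-oxohexyl]-2,3-dimethyl-8-(3-methylbut-2-en-1-yl)-4,7-dioxo-3,4,7,8-tetrahydro-2H-chromen-6-yl]hexanoate (enol geometry undefined) | CC(=O)CCC(C[C@@]1(CC=C(C)C)C(=O)C([C@@H](CCC)CC(=O)OC)=C(O)C2=C1O[C@H](C)[C@H](C)C2=O)=C(C)O | intermediate
15 | methyl (3S)-3-[(2R,3S,8R)-8-[(2R)-2-acetyl-5-oxohexyl]-5-hydroxy-2,3-dimethyl-8-(3-methylbut-2-en-1-yl)-4,7-dioxo-3,4,7,8-tetrahydro-2H-chromen-6-yl]hexanoate | CC(=O)CC[C@H](C[C@@]1(CC=C(C)C)C(=O)C([C@@H](CCC)CC(=O)OC)=C(O)C2=C1O[C@H](C)[C@H](C)C2=O)C(C)=O | intermediate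
16 | methyl (3S)-3-[(2R,3S,8R)-8-[(2R)-2-acetyl-5-methylhex-5-en-1-yl]-5-hydroxy-2,3-dimethyl-8-(3-methylbut-2-en-1-yl)-4,7-dioxo-3,4,7,8-tetrahydro-2H-chromen-6-yl]hexanoate | C=C(C)CC[C@H](C[C@@]1(CC=C(C)C)C(=O)C([C@@H](CCC)CC(=O)OC)=C(O)C2=C1O[C@H](C)[C@H](C)C2=O)C(C)=O | intermediate
17 | methyl (3S)-3-[(2R,3S,8R)-5-hydroxy-2,3-dimethyl-8-(3-methylbut-2-en-1-yl)-8-[(2R)-5-methyl-2-(prop-1-en-2-yl)hex-5-en-1-yl]-4,7-dioxo-3,4,7,8-tetrahydro-2H-chromen-6-yl]hexanoate | C=C(C)CC[C@H](C[C@@]1(CC=C(C)C)C(=O)C([C@@H](CCC)CC(=O)OC)=C(O)C2=C1O[C@H](C)[C@H](C)C2=O)C(=C)C | intermediate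
18 | (3S)-3-[(2R,3S,8R)-5-hydroxy-2,3-dimethyl-8-(3-methylbut-2-en-1-yl)-8-[(2R)-5-methyl-2-(prop-1-en-2-yl)hex-5-en-1-yl]-4,7-dioxo-3,4,7,8-tetrahydro-2H-chromen-6-yl]hexanoic acid | C=C(C)CC[C@H](C[C@@]1(CC=C(C)C)C(=O)C([C@@H](CCC)CC(=O)O)=C(O)C2=C1O[C@H](C)[C@H](C)C2=O)C(=C)C | target

**Step count**
Total steps: 9. Longest linear sequence: 8 (steps 1 to 5, then 7 to 9; step 6 makes the acceptor).

**Steps most likely to fail**

Step 7 (the proposed new step). Risks: face control at C8, face control of the enol protonation (the α-acetyl centre cannot be corrected later), slowing of turnover because the product is a stronger acid than 11, and reversible O-addition. The fallback uses known chemistry, sets out from 11 and comes back to the route at 15, building the two centres one at a time. Phase-transfer alkylative dearomatisation of 11 with acrolein (N-(9-anthracenylmethyl)cinchonidinium bromide, CsOH·H2O, toluene, −50 °C) gives the C8 3-oxopropyl aldehyde F1, with C8 set by the chiral ammonium ion pair. Enamine-catalysed Michael addition of F1 to methyl vinyl ketone 12 ((R)-α,α-diphenylprolinol trimethylsilyl ether, 4-nitrophenol co-catalyst, CH2Cl2, 4 °C) gives the keto aldehyde F2, with the side-chain CH set by the catalyst. Aldehyde-selective methyl addition with MeTi(OiPr)3 (THF, −40 °C) gives the secondary carbinol F3, and Dess–Martin oxidation of F3 gives 15.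

Step 5. Risks: O- instead of C-prenylation, over-prenylation, and methoxide-induced C3 epimerisation or retro-oxa-Michael opening of the cis-chromanone. The fallback works under neutral conditions, sets out from 8 and comes back to the route at 11. O-alkylation of the single free phenol of 8 with tert-butyl 2-methylbut-3-en-2-yl carbonate and Pd(PPh3)4 (THF, 0 °C) gives the 1,1-dimethylallyl aryl ether F4. Aromatic Claisen rearrangement (toluene, 110 °C) moves the group to the only free ortho carbon with allyl inversion, giving the C-prenyl lactone F5. Mild methanolysis of the aryl lactone of F5 (MeOH, Et3N, 40 °C) gives 11.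

Step 8. Risks: ylide-induced enolisation and intramolecular aldol of the 1,5-diketone, erosion of the centre α to the acetyl group, and incomplete second methylenation. The fallback is a non-basic addition/elimination, sets out from 15 and comes back to the route at 17. Addition of TMSCH2MgCl/CeCl3 (THF, −78 °C) to both ketones of 15 gives the bis(β-hydroxysilane) F6, and Peterson elimination of F6 with HF·pyridine (THF, 0 °C) gives 17.

**Further compounds**
F1 | step 7 | methyl (3S)-3-[(2R,3S,8S)-5-hydroxy-2,3-dimethyl-8-(3-methylbut-2-en-1-yl)-4,7-dioxo-8-(3-oxopropyl)-3,4,7,8-tetrahydro-2H-chromen-6-yl]hexanoate (same spatial arrangement at C8 as 15) | O=CCC[C@@]1(CC=C(C)C)C(=O)C([C@@H](CCC)CC(=O)OC)=C(O)C2=C1O[C@H](C)[C@H](C)C2=O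
F2 | step 7 | methyl (3S)-3-[(2R,3S,8R)-8-[(2R)-2-formyl-5-oxohexyl]-5-hydroxy-2,3-dimethyl-8-(3-methylbut-2-en-1-yl)-4,7-dioxo-3,4,7,8-tetrahydro-2H-chromen-6-yl]hexanoate | CC(=O)CC[C@H](C[C@@]1(CC=C(C)C)C(=O)C([C@@H](CCC)CC(=O)OC)=C(O)C2=C1O[C@H](C)[C@H](C)C2=O)C=O
F3 | step 7 | methyl (3S)-3-[(2R,3S,8R)-5-hydroxy-8-[(2R)-2-(1-hydroxyethyl)-5-oxohexyl]-2,3-dimethyl-8-(3-methylbut-2-en-1-yl)-4,7-dioxo-3,4,7,8-tetrahydro-2H-chromen-6-yl]hexanoate (carbinol epimers) | CC(=O)CC[C@H](C[C@@]1(CC=C(C)C)C(=O)C([C@@H](CCC)CC(=O)OC)=C(O)C2=C1O[C@H](C)[C@H](C)C2=O)C(C)O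
F4 | step 5 | (4S,8R,9S)-8,9-dimethyl-5-[(2-methylbut-3-en-2-yl)oxy]-4-propyl-3,4,8,9-tetrahydro-2H,10H-pyrano[2,3-f]chromene-2,10-dione | O=C1C[C@H](CCC)c2c(OC(C)(C)C=C)cc3O[C@H](C)[C@H](C)C(=O)c3c2O1
F5 | step 5 | (4S,8R,9S)-5-hydroxy-8,9-dimethyl-6-(3-methylbut-2-en-1-yl)-4-propyl-3,4,8,9-tetrahydro-2H,10H-pyrano[2,3-f]chromene-2,10-dione | O=C1C[C@H](CCC)c2c(O)c(CC=C(C)C)c3O[C@H](C)[C@H](C)C(=O)c3c2O1
F6 | step 8 | methyl (3S)-3-[(2R,3S,8R)-5-hydroxy-8-[5-hydroxy-2-(2-hydroxy-1-(trimethylsilyl)propan-2-yl)-5-methyl-6-(trimethylsilyl)hexyl]-2,3-dimethyl-8-(3-methylbut-2-en-1-yl)-4,7-dioxo-3,4,7,8-tetrahydro-2H-chromen-6-yl]hexanoate (side-chain CH as in 15; carbinol epimers) | C[Si](C)(C)CC(C)(O)CC[C@H](C[C@@]1(CC=C(C)C)C(=O)C([C@@H](CCC)CC(=O)OC)=C(O)C2=C1O[C@H](C)[C@H](C)C2=O)C(C)(O)C[Si](C)(C)C
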